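The route reads the tetrasubstituted C8=C9 alkene of ring B and its C11H2 neighbour as a C8=C9=C11 allene plus hydride, and cuts the C4–C5 and C9–C10 bonds of the decalin (rings A and B) back to a squalene-like chain; with no oxygen at C3, only H+ and H− are missing. In one operation a chiral proton donor protonates the terminal C3=C4 alkene, rings A and B close in a chair–chair cascade onto the central allene carbon C9, C5 and C10 are set trans (5S,10S), and a silane reduces the C8–C9–C11 allyl cation at C11. The precursor is a C30 monocyclic allene-polyene carrying the 17S methylenecyclohexane ring and the E C13=C14 alkene.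

Key step: step 15

Assumption: locants follow drimane numbering (C1–C10 decalin with C4 the gem-dimethyl carbon, C5 the ring-fusion CH, C10 the ring-fusion carbon bearing methyl; C11 on C9, then C12, then the E C13=C14 alkene; C17 the stereocentre of the methylenecyclohexane ring); the ligand of step 2 and the acid of step 15 are the enantiomers expected by analogy with simpler substrates, and the mirror-image reagent would be taken if the sense proved opposite; (E)-geranylacetone is bought free of its Z isomer.

Step 1
Reactants: 1 2-(2-bromoethyl)-2-methyl-1,3-dioxolane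
Product: 3 bis[2-(2-methyl-1,3-dioxolan-2-yl)ethyl]zinc, via Grignard reagent 2 (not isolated)
Conditions: 1 (2 equiv per zinc), Mg, THF, 20 °C; ZnCl2 (0.5 equiv relative to 1), Et2O, 0 → 20 °C; 1,4-dioxane, filtration under argon, solvent change to toluene
Reagents that add atoms: zinc chloride, Cl[Zn]Cl; second equivalent of bromide 1, CC1(CCBr)OCCO1
Why: Magnesium insertion into the primary bromide and transmetalation of two molecules of the resulting Grignard reagent with one ZnCl2 (Grignard formation followed by salt metathesis) is standard for this ketal-protected halide as long as the Grignard reagent stays at or below room temperature, so both alkyl groups of 3 come from 1, and precipitating the magnesium halide with dioxane leaves a salt-free dialkylzinc, which the copper catalyst of the next step needs for high selectivity.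

Step 2
Reactants: 3 bis[2-(2-methyl-1,3-dioxolan-2-yl)ethyl]zinc; 4 4,4-dimethylcyclohex-2-en-1-one; 5 N,N-dimethylmethyleneiminium iodide (Eschenmoser's salt)
Product: 7 (3R)-2-[(dimethylamino)methyl]-4,4-dimethyl-3-[2-(2-methyl-1,3-dioxolan-2-yl)ethyl]cyclohexan-1-one, via alkylzinc enolate 6 (not isolated)
Conditions: Cu(OTf)2 (2 mol %), (S)-binaphthol bis[(R)-1-phenylethyl]amine phosphoramidite (4 mol %), toluene, −30 °C; then 5, CH2Cl2, −30 → 20 °C; aq. NH4Cl/NH3 (pH 9)
Reagents that add atoms: none
Why: Copper-catalysed enantioselective conjugate addition of a dialkylzinc under binaphthol phosphoramidite control is particularly face-selective for 4,4-disubstituted cyclohexenones, so the ligand sets the β-carbon (the later C17) as drawn, and the regiodefined zinc enolate is then intercepted at C2 by the iminium ion in a Mannich reaction, the aminomethyl group being expected to enter trans to the new side chain at a centre that is removed in step 3.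

Step 3
Reactants: 7 (3R)-2-[(dimethylamino)methyl]-4,4-dimethyl-3-[2-(2-methyl-1,3-dioxolan-2-yl)ethyl]cyclohexan-1-one
Product: 9 (3S)-4,4-dimethyl-2-methylidene-3-[2-(2-methyl-1,3-dioxolan-2-yl)ethyl]cyclohexan-1-one, via trimethylammonium iodide 8 (not isolated)
Conditions: MeI, Et2O, 20 °C; then aq. NaHCO3, CH2Cl2, 20 °C; crude 9 taken on at once
Reagents that add atoms: none
Why: Exhaustive N-methylation turns the amine into a leaving group and mild base then expels trimethylamine from the β-ammonium ketone (quaternisation and β-elimination of a Mannich base), which gives the exocyclic enone without touching the stereocentre, whose descriptor changes from R to S only because the CIP ranking of its ring neighbours changes.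

Step 4
Reactants: 9 (3S)-4,4-dimethyl-2-methylidene-3-[2-(2-methyl-1,3-dioxolan-2-yl)ethyl]cyclohexan-1-one
Product: 10 (3S)-4,4-dimethyl-2-methylidene-3-[2-(2-methyl-1,3-dioxolan-2-yl)ethyl]cyclohexan-1-ol as a mixture of C1 epimers
Conditions: NaBH4, CeCl3·7H2O, MeOH, −40 °C
Reagents that add atoms: none
Why: The Luche reduction gives clean 1,2-addition of hydride to the exocyclic enone, and the configuration of the new carbinol carbon does not matter because that carbon becomes a CH2 group in step 6.

Step 5
Reactants: 10 (3S)-4,4-dimethyl-2-methylidene-3-[2-(2-methyl-1,3-dioxolan-2-yl)ethyl]cyclohexan-1-ol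
Product: 11 methyl carbonate of allylic alcohol 10
Conditions: ClCO2Me, pyridine, DMAP (cat.), CH2Cl2, 0 °C
Reagents that add atoms: methyl chloroformate, COC(=O)Cl
Why: Acylation of the secondary allylic alcohol with a chloroformate under nucleophilic catalysis is unexceptional and installs the leaving group that zerovalent palladium ionises in the next step.

Step 6
Reactants: 11 methyl carbonate of allylic alcohol 10
Product: 12 2-{2-[(1S)-2,2-dimethyl-6-methylidenecyclohexyl]ethyl}-2-methyl-1,3-dioxolane
Conditions: Pd(OAc)2 (5 mol %), PBu3 (20 mol %), HCO2NH4, THF, 40 °C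
Reagents that add atoms: none
Why: Palladium-catalysed formate hydrogenolysis of an allylic carbonate (π-allylpalladium formate, loss of CO2, hydride delivery) places hydrogen on the more substituted ring terminus of the allyl unit when a trialkylphosphine is the ligand, so the less substituted exocyclic methylene is kept and the neighbouring stereocentre, which is not part of the allyl system, is untouched.

Step 7
Reactants: 12 2-{2-[(1S)-2,2-dimethyl-6-methylidenecyclohexyl]ethyl}-2-methyl-1,3-dioxolane
Product: 13 (S)-γ-dihydroionone, 4-[(1S)-2,2-dimethyl-6-methylidenecyclohexyl]butan-2-one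
Conditions: PPTS (cat.), acetone/H2O, 50 °C
Reagents that add atoms: water, O
Why: Acetal hydrolysis with a weak pyridinium acid frees the methyl ketone under conditions too mild to move the exocyclic alkene into the ring.

Step 8
Reactants: 13 (S)-γ-dihydroionone; 14 triethyl phosphonoacetate
Product: 15 ethyl (2E)-5-[(1S)-2,2-dimethyl-6-methylidenecyclohexyl]-3-methylpent-2-enoate
Conditions: NaH, THF, 0 → 50 °C; E ester separated from the minor Z ester on silica gel
Reagents that add atoms: none
Why: The Horner–Wadsworth–Emmons olefination of a methyl ketone with a stabilised phosphonate anion favours the E trisubstituted enoate, and the geometrical isomers of such esters should differ enough in polarity for chromatographic separation.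

Step 9
Reactants: 15 ethyl (2E)-5-[(1S)-2,2-dimethyl-6-methylidenecyclohexyl]-3-methylpent-2-enoate
Product: 16 (2E)-5-[(1S)-2,2-dimethyl-6-methylidenecyclohexyl]-3-methylpent-2-en-1-ol
Conditions: i-Bu2AlH (2.2 equiv), CH2Cl2, −78 °C; aq. potassium sodium tartrate
Reagents that add atoms: none
Why: i-Bu2AlH reduces the conjugated ester directly to the allylic alcohol at low temperature (1,2-hydride reduction) without touching either alkene or the alkene geometry.

Step 10
Reactants: 16 (2E)-5-[(1S)-2,2-dimethyl-6-methylidenecyclohexyl]-3-methylpent-2-en-1-ol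
Product: 17 (1S)-1-[(3E)-5-bromo-3-methylpent-3-en-1-yl]-2,2-dimethyl-6-methylidenecyclohexane
Conditions: CBr4, PPh3, CH2Cl2, 0 °C; used crude after filtration through a short pad
Reagents that add atoms: carbon tetrabromide, BrC(Br)(Br)Br
Why: The Appel reaction converts the primary allylic alcohol into the bromide by SN2 displacement of an oxyphosphonium ion under neutral conditions, so neither allylic transposition, loss of the E geometry nor acid-induced migration of the exocyclic methylene is expected.

Step 11
Reactants: 18 (E)-geranylacetone, (5E)-6,10-dimethylundeca-5,9-dien-2-one; 19 ethynylmagnesium bromide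
Product: 20 (6E)-3,7,11-trimethyldodeca-6,10-dien-1-yn-3-ol (racemic)
Conditions: THF, 0 → 20 °C; aq. NH4Cl
Reagents that add atoms: none
Why: Grignard 1,2-addition of the acetylide to the unhindered methyl ketone is straightforward, and the racemic carbinol carbon is of no consequence because it becomes the sp2 carbon C8.

Step 12
Reactants: 17 (1S)-1-[(3E)-5-bromo-3-methylpent-3-en-1-yl]-2,2-dimethyl-6-methylidenecyclohexane; 20 (6E)-3,7,11-trimethyldodeca-6,10-dien-1-yn-3-ol
Product: 21 (6E,14E)-17-[(1S)-2,2-dimethyl-6-methylidenecyclohexyl]-2,6,10,15-tetramethylheptadeca-2,6,14-trien-11-yn-10-ol (both carbinol epimers)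
Conditions: CuI (10 mol %), K2CO3, n-Bu4NCl, DMF, 20 °C
Reagents that add atoms: none
Why: Under carbonate base a copper acetylide forms catalytically from the terminal alkyne and displaces the primary allylic bromide at its α-carbon (copper-catalysed alkynyl–allyl SN2 coupling), which joins the two C15 halves at C11–C12 with retention of the E alkene, while the tertiary hydroxyl needs no protection.

Step 13
Reactants: 21 C30 tertiary propargylic alcohol
Product: 23 methyl carbonate of propargylic alcohol 21, via lithium alkoxide 22 (not isolated)
Conditions: n-BuLi (1.05 equiv), THF, −78 °C; ClCO2Me, −78 → 0 °C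
Reagents that add atoms: methyl chloroformate, COC(=O)Cl
Why: A tertiary propargylic alcohol is too hindered for amine-base acylation but its lithium alkoxide reacts cleanly with the chloroformate (O-acylation), and one equivalent of n-BuLi at −78 °C removes only the hydroxyl proton.

Step 14
Reactants: 23 methyl carbonate of propargylic alcohol 21
Product: 24 (6E,14E)-17-[(1S)-2,2-dimethyl-6-methylidenecyclohexyl]-2,6,10,15-tetramethylheptadeca-2,6,10,11,14-pentaene (both allene epimers)
Conditions: Pd2(dba)3·CHCl3 (2.5 mol %), PBu3 (10 mol %), HCO2NH4, THF, 30 °C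
Reagents that add atoms: none
Why: Zerovalent palladium ionises the propargylic carbonate in an SN2' sense to a σ-allenylpalladium species bearing the metal on C11, formate replaces methoxide and loses CO2, and reductive elimination places hydride on C11 (palladium-catalysed formate hydrogenolysis of a propargylic carbonate), which gives the trisubstituted C8=C9=C11 allene as two epimers about the allene axis that converge in step 15.

Step 15
Reactants: 24 C30 monocyclic allene-polyene
Product: 26 target CNP0271776.1, via bicyclic allyl cation 25 (not isolated)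
Conditions: preformed 1:1 complex of (R)-2'-(2-fluorobenzyloxy)-1,1'-binaphthalen-2-ol and SnCl4 (0.95 equiv), Et3SiH (10 equiv), toluene, −78 °C; Et3N quench at −78 °C
Reagents that add atoms: none
Why: Proposed new method: the binaphthol monoether–SnCl4 complex is a chiral, non-nucleophilic proton donor that should protonate C3 of the terminal isopropylidene while the C5=C10 alkene adds to the developing C4 cation (ring A, 6-endo, chair) and the C10 cation then adds to the central allene carbon C9 (ring B, 6-endo, chair), which leaves a tertiary C8 cation that flattens into the C8–C9–C11 allyl cation 25, and triethylsilane transfers hydride to its secondary terminus C11 to fix the tetrasubstituted C8=C9 alkene. The closest known reaction types are enantioselective proton-initiated polyene bicyclisations with binaphthol–SnCl4 acids, cation additions to the central carbon of allenes, and silane interception of allyl cations in interrupted Nazarov reactions, but their union in one cascade is not known. C5 and C10 are formed together: the trans ring fusion follows from antiperiplanar addition across the E C5=C10 alkene in a chair–chair fold (substrate geometry), and the absolute sense 5S,10S follows from the enantiomer of the acid (reagent control), the remote C17 centre having no say. The step needs site selection among the alkenes, enantioface selection at C3=C4 and a defined position for the final alkene; the first rests on the steric preference of the bulky acid for the chain terminus and on π-participation by C5=C10, which the exocyclic methylene and the C13=C14 alkene lack, and the last on the allyl cation, which accepts hydride at the open CH terminus C11 and not at the ring carbon C8, so both allene epimers converge on one product. Because the acid is the limiting reagent, is consumed as the proton source and is quenched cold, the exocyclic methylene and the C13=C14 alkene are not left with acid and silane together.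

Compound list
1 | 2-(2-bromoethyl)-2-methyl-1,3-dioxolane | CC1(CCBr)OCCO1 | starting material
2 | [2-(2-methyl-1,3-dioxolan-2-yl)ethyl]magnesium bromide | CC1(CC[Mg]Br)OCCO1 | intermediate
3 | bis[2-(2-methyl-1,3-dioxolan-2-yl)ethyl]zinc | CC1(CC[Zn]CCC2(C)OCCO2)OCCO1 | intermediate
4 | 4,4-dimethylcyclohex-2-en-1-one | CC1(C)CCC(=O)C=C1 | starting material
5 | N,N-dimethylmethyleneiminium iodide (Eschenmoser's salt) | C=[N+](C)C.[I-] | starting material
6 | alkylzinc enolate, {[(3R)-4,4-dimethyl-3-[2-(2-methyl-1,3-dioxolan-2-yl)ethyl]cyclohex-1-en-1-yl]oxy}[2-(2-methyl-1,3-dioxolan-2-yl)ethyl]zinc | CC1(CC[Zn]OC2=C[C@@H](CCC3(C)OCCO3)C(C)(C)CC2)OCCO1 | intermediate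
7 | (3R)-2-[(dimethylamino)methyl]-4,4-dimethyl-3-[2-(2-methyl-1,3-dioxolan-2-yl)ethyl]cyclohexan-1-one (C2 epimers, trans expected to predominate) | CN(C)CC1C(=O)CCC(C)(C)[C@@H]1CCC2(C)OCCO2 | intermediate
8 | trimethylammonium iodide of 7 | C[N+](C)(C)CC1C(=O)CCC(C)(C)[C@@H]1CCC2(C)OCCO2.[I-] | intermediate
9 | (3S)-4,4-dimethyl-2-methylidene-3-[2-(2-methyl-1,3-dioxolan-2-yl)ethyl]cyclohexan-1-one (same spatial arrangement as in 7) | C=C1C(=O)CCC(C)(C)[C@@H]1CCC2(C)OCCO2 | intermediate
10 | (3S)-4,4-dimethyl-2-methylidene-3-[2-(2-methyl-1,3-dioxolan-2-yl)ethyl]cyclohexan-1-ol (C1 epimers) | C=C1C(O)CCC(C)(C)[C@@H]1CCC2(C)OCCO2 | intermediate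
11 | methyl carbonate of 10 | C=C1C(OC(=O)OC)CCC(C)(C)[C@@H]1CCC2(C)OCCO2 | intermediate
12 | 2-{2-[(1S)-2,2-dimethyl-6-methylidenecyclohexyl]ethyl}-2-methyl-1,3-dioxolane | C=C1CCCC(C)(C)[C@@H]1CCC2(C)OCCO2 | intermediate
13 | (S)-γ-dihydroionone, 4-[(1S)-2,2-dimethyl-6-methylidenecyclohexyl]butan-2-one | C=C1CCCC(C)(C)[C@@H]1CCC(C)=O | intermediate
14 | triethyl phosphonoacetate | CCOC(=O)CP(=O)(OCC)OCC | starting material
15 | ethyl (2E)-5-[(1S)-2,2-dimethyl-6-methylidenecyclohexyl]-3-methylpent-2-enoate | C=C1CCCC(C)(C)[C@@H]1CC/C(C)=C/C(=O)OCC | intermediate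
16 | (2E)-5-[(1S)-2,2-dimethyl-6-methylidenecyclohexyl]-3-methylpent-2-en-1-ol | C=C1CCCC(C)(C)[C@@H]1CC/C(C)=C/CO | intermediate
17 | (1S)-1-[(3E)-5-bromo-3-methylpent-3-en-1-yl]-2,2-dimethyl-6-methylidenecyclohexane | C=C1CCCC(C)(C)[C@@H]1CC/C(C)=C/CBr | intermediate
18 | (E)-geranylacetone, (5E)-6,10-dimethylundeca-5,9-dien-2-one | CC(=O)CC/C=C(C)/CCC=C(C)C | starting material
19 | ethynylmagnesium bromide | C#C[Mg]Br | starting material
20 | (6E)-3,7,11-trimethyldodeca-6,10-dien-1-yn-3-ol (racemic) | C#CC(C)(O)CC/C=C(C)/CCC=C(C)C | intermediate
21 | (6E,14E)-17-[(1S)-2,2-dimethyl-6-methylidenecyclohexyl]-2,6,10,15-tetramethylheptadeca-2,6,14-trien-11-yn-10-ol (carbinol epimers) | C=C1CCCC(C)(C)[C@@H]1CC/C(C)=C/CC#CC(C)(O)CC/C=C(C)/CCC=C(C)C | intermediate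
22 | lithium alkoxide of 21 | C=C1CCCC(C)(C)[C@@H]1CC/C(C)=C/CC#CC(C)(O[Li])CC/C=C(C)/CCC=C(C)C | intermediate
23 | methyl carbonate of 21 | C=C1CCCC(C)(C)[C@@H]1CC/C(C)=C/CC#CC(C)(OC(=O)OC)CC/C=C(C)/CCC=C(C)C | intermediate
24 | (6E,14E)-17-[(1S)-2,2-dimethyl-6-methylidenecyclohexyl]-2,6,10,15-tetramethylheptadeca-2,6,10,11,14-pentaene (allene epimers) | C=C1CCCC(C)(C)[C@@H]1CC/C(C)=C/CC=C=C(C)CC/C=C(C)/CCC=C(C)C | intermediate
25 | bicyclic C8–C9–C11 allyl cation (5S,10S,17S; C9=C11 geometry not fixed; drawn with the charge on C8) | C=C1CCCC(C)(C)[C@@H]1CC/C(C)=C/CC=C1[C+](C)CC[C@H]2C(C)(C)CCC[C@]12C | intermediate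
26 | target CNP0271776.1, (5S,10S)-drim-8-ene joined from C11 through C12H2 to the (13E)-alkene and the (17S)-2,2-dimethyl-6-methylidenecyclohexyl ring | C=C1CCCC(C)(C)[C@@H]1CC/C(C)=C/CCC1=C(C)CC[C@H]2C(C)(C)CCC[C@]12C | target

Total step count: 15 steps. Longest linear sequence: 14 steps (steps 1–10, then 12–15); step 11 is the only side-branch step.

Steps most likely to fail

1. Step 15. The acid may protonate the C13=C14 alkene or the exocyclic methylene instead of the chain terminus. Facial selection at C3=C4 may be incomplete, and because C17 is fixed this would show up as C5/C10 diastereomers that are hard to separate. The monocyclic C10 cation may lose a proton or be reduced by the silane before ring B closes. The allyl cation may lose a proton from C12 or be attacked by the C13=C14 alkene. The fallback uses known chemistry only, sets out from 17 and comes back at 26, taking C5 and C10 from the chiral pool. Bromide 17 would be treated with PhSO2Na in DMF to give the allylic phenyl sulfone F1. Separately, purchased (−)-drimenol F2 would be oxidised with Dess–Martin periodinane to drimenal F3, conjugated with DBU to drim-8-en-11-al F4, reduced with NaBH4/CeCl3·7H2O to drim-8-en-11-ol F5 and brominated with PBr3 and a trace of pyridine in Et2O to 11-bromodrim-8-ene F6. Sulfone F1 would be deprotonated with n-BuLi in THF–DMPU at −78 °C to the α-lithio sulfone F7 and alkylated with F6 to the C30 sulfone F8, which forms the C11–C12 bond. Reductive desulfonylation of F8 with LiBHEt3 and catalytic PdCl2(dppp) in THF, which delivers hydride to the less substituted allyl terminus C12, would then give 26.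

2. Step 2. C-aminomethylation of the hindered alkylzinc enolate may be slow in a non-polar medium, so that protonation at work-up gives the simple ketone, whose regiodefined enolate cannot be regenerated. Residual magnesium halide or THF from step 1 may also erode the facial selectivity. The fallback sets out from the zinc enolate 6 (made from 3 and 4 exactly as in step 2) and comes back at 7. The enolate would be silylated with TMSOTf and the trimethylsilyl enol ether F9 isolated. In a separate Mukaiyama-type Mannich reaction F9 would then be treated with 5 in CH2Cl2 to give 7, so that the regiochemistry is stored in an isolable compound and the iminium ion meets a more reactive, salt-free nucleophile.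

3. Step 14. The allenylpalladium intermediate may eliminate to a conjugated enyne or deliver hydride at C8 to give the alkyne. The doubly allylic C12 hydrogens of the skipped ene-yne and ene-allene may also migrate under palladium hydride or base, which would pull the unsaturation into conjugation. The fallback sets out from 20 and 17 and comes back at 24, with the order of events reversed so that steps 12 and 13 are also replaced. Alcohol 20 would be deprotonated with n-BuLi to the lithium alkoxide F10 and acylated with ClCO2Me to the methyl carbonate F11, a simple terminal-alkyne carbonate of the kind for which the formate hydrogenolysis is best established. Pd2(dba)3·CHCl3, PBu3 and HCO2NH4 would convert F11 into the terminal allene F12, (6E)-3,7,11-trimethyldodeca-1,2,6,10-tetraene. Deprotonation of F12 at its allenic CH2 terminus with n-BuLi in THF (−78 → −40 °C) would give the allenyllithium F13, and alkylation of F13 at that carbon with bromide 17 would form C11–C12 and give 24 directly.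

Further compounds
F1 | step 15 | (1S)-2,2-dimethyl-6-methylidene-1-[(3E)-3-methyl-5-(phenylsulfonyl)pent-3-en-1-yl]cyclohexane | C=C1CCCC(C)(C)[C@@H]1CC/C(C)=C/CS(=O)(=O)c1ccccc1
F2 | step 15 | (−)-drimenol, (5S,9S,10S)-drim-7-en-11-ol | OC[C@H]1C(C)=CC[C@H]2C(C)(C)CCC[C@]12C
F3 | step 15 | drimenal, (5S,9S,10S)-drim-7-en-11-al | O=C[C@H]1C(C)=CC[C@H]2C(C)(C)CCC[C@]12C
F4 | step 15 | (5S,10S)-drim-8-en-11-al | O=CC1=C(C)CC[C@H]2C(C)(C)CCC[C@]12C
F5 | step 15 | (5S,10S)-drim-8-en-11-ol | OCC1=C(C)CC[C@H]2C(C)(C)CCC[C@]12C
F6 | step 15 | (5S,10S)-11-bromodrim-8-ene | BrCC1=C(C)CC[C@H]2C(C)(C)CCC[C@]12C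
F7 | step 15 | α-lithio derivative of sulfone F1 | C=C1CCCC(C)(C)[C@@H]1CC/C(C)=C/C([Li])S(=O)(=O)c1ccccc1
F8 | step 15 | C30 sulfone, 12-(phenylsulfonyl) derivative of 26 (C12 epimers) | C=C1CCCC(C)(C)[C@@H]1CC/C(C)=C/C(CC1=C(C)CC[C@H]2C(C)(C)CCC[C@]12C)S(=O)(=O)c1ccccc1
F9 | step 2 | trimethylsilyl enol ether, {[(3R)-4,4-dimethyl-3-[2-(2-methyl-1,3-dioxolan-2-yl)ethyl]cyclohex-1-en-1-yl]oxy}trimethylsilane | C[Si](C)(C)OC1=C[C@@H](CCC2(C)OCCO2)C(C)(C)CC1
F10 | step 14 | lithium alkoxide of 20 | C#CC(C)(O[Li])CC/C=C(C)/CCC=C(C)C
F11 | step 14 | methyl carbonate of 20 | C#CC(C)(OC(=O)OC)CC/C=C(C)/CCC=C(C)C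
F12 | step 14 | (6E)-3,7,11-trimethyldodeca-1,2,6,10-tetraene | C=C=C(C)CC/C=C(C)/CCC=C(C)C
F13 | step 14 | 1-lithio derivative of allene F12 | [Li]C=C=C(C)CC/C=C(C)/CCC=C(C)C
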